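**Retrosynthetic overview**

1. Target (2S)-flavanone ⇐ acidic removal of two MOM ethers ⇐ ligand-controlled CuH 1,4-reduction of the corresponding flavone, which sets C2 last on a flat pyranone.
2. Flavone ⇐ one-pot anionic [3+3] annulation of two halves: C3–C4 by C-acylation of the lithium enolate of the ring B/D methyl ketone with a ring A 2-fluorobenzoyl chloride, then O1–C8a by intramolecular SNAr of the enolate oxygen; ring C is the last ring formed.
3. Enabling feature: in ring C the carbonyl carbon C4 sits on C4a, ortho to C8a, which carries O1. Ring A can therefore act as a 1,3-dielectrophile (acyl C4 plus a C8a–F bond activated by the ortho C4=O), matched by the C3–C2–O1 enolate once C2 is raised to the sp2 (flavone) oxidation level.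
4. Ring A half ⇐ 4-bromo-3-fluorophenol: the MOM ether directs lithiation to the carbon between F and OMOM (future C8) for prenylation; Br is then converted into the C4 acyl chloride.
5. Ring B/D half ⇐ 2,2-dimethylchroman-7-ol (pyran ring D present from the start): C6 acetylation, DDQ dehydrogenation to the 2H-chromene, MOM protection.

Key step: step 8

Remark: 2,2-dimethylchroman-7-ol is taken as a purchasable building block, and the ligand antipode in step 9 is written as (S) and is to be exchanged for (R) if a test reduction shows the 2R product.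

**Route**

Step 1
Reactants: 1 4-bromo-3-fluorophenol
Product: 2 1-bromo-2-fluoro-4-(methoxymethoxy)benzene
Conditions: MOMCl, K2CO3, acetone, 0 °C to rt
Reagents that add atoms: chloromethyl methyl ether (MOMCl), COCCl
Why: Williamson-type O-alkylation of the acidic fluorophenol under carbonate base gives the MOM ether, which is stable to the organometallic steps and is the directing group for step 2.

Step 2
Reactants: 2 1-bromo-2-fluoro-4-(methoxymethoxy)benzene
Product: 5 1-bromo-2-fluoro-4-(methoxymethoxy)-3-(3-methylbut-2-en-1-yl)benzene, via aryllithium 3 (not isolated), via arylcopper 4 (not isolated)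
Conditions: LiN(i-Pr)2, THF, −78 °C; CuBr·SMe2, −78 °C; prenyl bromide, −78 to 0 °C
Reagents that add atoms: prenyl bromide (1-bromo-3-methylbut-2-ene), CC(C)=CCBr
Why: Directed ortho-metalation: the amide base removes the proton flanked by fluorine and the OMOM group (the most acidic ring position, and the C–Br bond is inert to an amide base at −78 °C), transmetalation of 3 to copper forestalls loss of LiF, and arylcopper 4 alkylates prenyl bromide at its unhindered α-carbon (SN2), which fixes the prenyl group on the future C8.

Step 3
Reactants: 5 1-bromo-2-fluoro-4-(methoxymethoxy)-3-(3-methylbut-2-en-1-yl)benzene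
Product: 8 2-fluoro-4-(methoxymethoxy)-3-(3-methylbut-2-en-1-yl)benzoic acid, via aryllithium 6 (not isolated), via lithium carboxylate 7 (not isolated)
Conditions: n-BuLi, THF, −78 °C; CO2 (g), −78 °C to rt; then 1 M HCl to pH 3, 0 °C
Reagents that add atoms: carbon dioxide, O=C=O
Why: Bromine–lithium exchange at −78 °C is faster than deprotonation and cold enough that the ortho-fluoro aryllithium 6 keeps its fluoride, and carboxylation with CO2 followed by mild acidification (tolerated by the MOM ether) installs the carbon that becomes C4.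

Step 4
Reactants: 8 2-fluoro-4-(methoxymethoxy)-3-(3-methylbut-2-en-1-yl)benzoic acid
Product: 9 2-fluoro-4-(methoxymethoxy)-3-(3-methylbut-2-en-1-yl)benzoyl chloride
Conditions: 1-chloro-N,N,2-trimethylprop-1-en-1-amine, CH2Cl2, 0 °C to rt; volatiles removed, used crude
Reagents that add atoms: 1-chloro-N,N,2-trimethylprop-1-en-1-amine, CC(C)=C(Cl)N(C)C
Why: The α-chloroenamine turns the acid into its chloride under neutral conditions (the by-product is an amide and no HCl is released), so the MOM ether and the prenyl alkene survive.

Step 5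
Reactants: 10 2,2-dimethylchroman-7-ol
Product: 12 1-(7-hydroxy-2,2-dimethylchroman-6-yl)ethan-1-one, via aryl acetate 11 (not isolated)
Conditions: AcCl, Hf(OTf)4 (5 mol %), toluene/MeNO2, 100 °C
Reagents that add atoms: acetyl chloride, CC(Cl)=O
Why: Metal triflate-catalysed direct C-acylation of a phenol (O-acetylation to 11, then Fries rearrangement) places the acetyl group ortho to the hydroxyl and para to the ring oxygen, at C6, as in the acylation of 3-alkoxyphenols, because C8 between the two oxygens is the more hindered ortho site.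

Step 6
Reactants: 12 1-(7-hydroxy-2,2-dimethylchroman-6-yl)ethan-1-one
Product: 13 1-(7-hydroxy-2,2-dimethyl-2H-chromen-6-yl)ethan-1-one
Conditions: DDQ (1.2 equiv), 1,4-dioxane, 100 °C
Reagents that add atoms: none
Why: DDQ dehydrogenation of a 2,2-dimethylchroman to the 2H-chromene, by hydride abstraction from benzylic C4 (activated by the para 7-OH and the ortho ring oxygen) and proton loss from C3, stops at the chromene since C2 is quaternary.

Step 7
Reactants: 13 1-(7-hydroxy-2,2-dimethyl-2H-chromen-6-yl)ethan-1-one
Product: 14 1-[7-(methoxymethoxy)-2,2-dimethyl-2H-chromen-6-yl]ethan-1-one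
Conditions: MOMCl, K2CO3, acetone, reflux
Reagents that add atoms: chloromethyl methyl ether (MOMCl), COCCl
Why: O-alkylation of the hydrogen-bonded phenol with MOMCl masks the acidic OH, so that step 8 needs base only for the enolate and the diketone and the phenol cannot be acylated.

Step 8
Reactants: 14 1-[7-(methoxymethoxy)-2,2-dimethyl-2H-chromen-6-yl]ethan-1-one; 9 2-fluoro-4-(methoxymethoxy)-3-(3-methylbut-2-en-1-yl)benzoyl chloride
Product: 17 7-(methoxymethoxy)-2-[7-(methoxymethoxy)-2,2-dimethyl-2H-chromen-6-yl]-8-(3-methylbut-2-en-1-yl)-4H-chromen-4-one, via lithium enolate 15 (not isolated), via lithium diketonate 16 (not isolated)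
Conditions: LiN(SiMe3)2 (2.2 equiv), THF, −78 °C; 9, −78 to 0 °C; then DMF added, THF distilled off, 100 °C
Reagents that add atoms: none
Why: The lithium enolate 15 attacks the acyl chloride carbon of 9 (Claisen-type C-acylation, forming C3–C4), and the second equivalent of base converts the 1,3-diketone at once into diketonate 16, which blocks a second acylation and lets any O-acylated material be recycled by acyl transfer. On heating in DMF the enolate oxygen on C2 adds to the fluorine-bearing C8a, ortho to the C4 carbonyl, through a Meisenheimer-type transition structure and fluoride is expelled (intramolecular SNAr, forming O1–C8a), the precipitation of LiF making the closure irreversible. The closest known reaction type is the one-pot C-acylation/SNAr synthesis of chromones and flavones from 2-fluorobenzoyl chlorides and methyl ketone enolates. Ring C closes by a 6-endo-trig conjugate addition of oxygen to the C8a=C4a–C4=O unit followed by elimination; no stereocentre is created because C2 stays sp2 at the flavone oxidation level and is set by the catalyst in step 9. The step needs C- over O-acylation (lithium counter-ion, −78 °C, excess amide base) and a single site of ring closure; the substrate secures the latter, since only the oxygen on C2 can reach C8a through a six-membered transition state and C8a carries the only leaving group, activated by the ortho carbonyl. The ortho prenyl and para OMOM groups should slow the displacement without redirecting it, and the MOM ethers, the prenyl alkene and the chromene are inert to amide base and fluoride.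

Step 9
Reactants: 17 7-(methoxymethoxy)-2-[7-(methoxymethoxy)-2,2-dimethyl-2H-chromen-6-yl]-8-(3-methylbut-2-en-1-yl)-4H-chromen-4-one
Product: 19 (2S)-7-(methoxymethoxy)-2-[7-(methoxymethoxy)-2,2-dimethyl-2H-chromen-6-yl]-8-(3-methylbut-2-en-1-yl)-2,3-dihydro-4H-chromen-4-one, via silyl enol ether 18 (not isolated)
Conditions: Cu(OAc)2 (5 mol %), (S)-DTBM-SEGPHOS (5.5 mol %), (EtO)2MeSiH (2 equiv), toluene, 0 °C; then AcOH/H2O/THF, 0 °C
Reagents that add atoms: none
Why: Ligand-controlled 1,4-hydrocupration (enantioselective CuH conjugate reduction of a β,β-disubstituted enone, a reaction type known for chromones): the chiral bisphosphine copper hydride formed in situ delivers hydride to one face of C2 of the planar pyranone, so the C2 stereocentre is set by the ligand, trapping of the enolate as silyl enol ether 18 in the absence of an alcohol protects the new stereocentre from base-induced ring opening, and the isolated prenyl alkene and the hindered chromene alkene are not reduced.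

Step 10
Reactants: 19 (2S)-7-(methoxymethoxy)-2-[7-(methoxymethoxy)-2,2-dimethyl-2H-chromen-6-yl]-8-(3-methylbut-2-en-1-yl)-2,3-dihydro-4H-chromen-4-one
Product: 20 (2S)-7-hydroxy-2-(7-hydroxy-2,2-dimethyl-2H-chromen-6-yl)-8-(3-methylbut-2-en-1-yl)-2,3-dihydro-4H-chromen-4-one
Conditions: 3 M HCl (aq)/MeOH, 40 °C
Reagents that add atoms: none
Why: Acid-catalysed acetal exchange with methanol cleaves both MOM ethers, the C2 stereocentre is configurationally stable under mild acid (flavanones racemise by base-induced ring opening), and the low temperature should spare the prenyl and chromene alkenes.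

**Compound list**

1 | 4-bromo-3-fluorophenol | Oc1ccc(Br)c(F)c1 | starting material
2 | 1-bromo-2-fluoro-4-(methoxymethoxy)benzene | COCOc1ccc(Br)c(F)c1 | intermediate
3 | [3-bromo-2-fluoro-6-(methoxymethoxy)phenyl]lithium | COCOc1ccc(Br)c(F)c1[Li] | intermediate
4 | [3-bromo-2-fluoro-6-(methoxymethoxy)phenyl]copper | COCOc1ccc(Br)c(F)c1[Cu] | intermediate
5 | 1-bromo-2-fluoro-4-(methoxymethoxy)-3-(3-methylbut-2-en-1-yl)benzene | COCOc1ccc(Br)c(F)c1CC=C(C)C | intermediate
6 | [2-fluoro-4-(methoxymethoxy)-3-(3-methylbut-2-en-1-yl)phenyl]lithium | COCOc1ccc([Li])c(F)c1CC=C(C)C | intermediate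
7 | lithium 2-fluoro-4-(methoxymethoxy)-3-(3-methylbut-2-en-1-yl)benzoate | [Li+].COCOc1ccc(C(=O)[O-])c(F)c1CC=C(C)C | intermediate
8 | 2-fluoro-4-(methoxymethoxy)-3-(3-methylbut-2-en-1-yl)benzoic acid | COCOc1ccc(C(=O)O)c(F)c1CC=C(C)C | intermediate
9 | 2-fluoro-4-(methoxymethoxy)-3-(3-methylbut-2-en-1-yl)benzoyl chloride | COCOc1ccc(C(=O)Cl)c(F)c1CC=C(C)C | intermediate
10 | 2,2-dimethylchroman-7-ol | CC1(C)CCc2ccc(O)cc2O1 | starting material
11 | 2,2-dimethylchroman-7-yl acetate | CC(=O)Oc1ccc2CCC(C)(C)Oc2c1 | intermediate
12 | 1-(7-hydroxy-2,2-dimethylchroman-6-yl)ethan-1-one | CC(=O)c1cc2CCC(C)(C)Oc2cc1O | intermediate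
13 | 1-(7-hydroxy-2,2-dimethyl-2H-chromen-6-yl)ethan-1-one | CC(=O)c1cc2C=CC(C)(C)Oc2cc1O | intermediate
14 | 1-[7-(methoxymethoxy)-2,2-dimethyl-2H-chromen-6-yl]ethan-1-one | CC(=O)c1cc2C=CC(C)(C)Oc2cc1OCOC | intermediate
15 | lithium 1-[7-(methoxymethoxy)-2,2-dimethyl-2H-chromen-6-yl]ethen-1-olate | [Li+].C=C([O-])c1cc2C=CC(C)(C)Oc2cc1OCOC | intermediate
16 | lithium enolate of 1-[2-fluoro-4-(methoxymethoxy)-3-(3-methylbut-2-en-1-yl)phenyl]-3-[7-(methoxymethoxy)-2,2-dimethyl-2H-chromen-6-yl]propane-1,3-dione | [Li+].COCOc1ccc(C(=O)C=C([O-])c2cc3C=CC(C)(C)Oc3cc2OCOC)c(F)c1CC=C(C)C | intermediate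
17 | 7-(methoxymethoxy)-2-[7-(methoxymethoxy)-2,2-dimethyl-2H-chromen-6-yl]-8-(3-methylbut-2-en-1-yl)-4H-chromen-4-one | CC(C)=CCc1c(OCOC)ccc2c1oc(-c1cc3c(cc1OCOC)OC(C)(C)C=C3)cc2=O | intermediate
18 | diethoxy(methyl){[(2S)-7-(methoxymethoxy)-2-[7-(methoxymethoxy)-2,2-dimethyl-2H-chromen-6-yl]-8-(3-methylbut-2-en-1-yl)-2H-chromen-4-yl]oxy}silane | CC(C)=CCc1c(OCOC)ccc2c1O[C@H](c1cc3c(cc1OCOC)OC(C)(C)C=C3)C=C2O[Si](C)(OCC)OCC | intermediate
19 | (2S)-7-(methoxymethoxy)-2-[7-(methoxymethoxy)-2,2-dimethyl-2H-chromen-6-yl]-8-(3-methylbut-2-en-1-yl)-2,3-dihydro-4H-chromen-4-one | CC(C)=CCc1c(OCOC)ccc2c1O[C@H](c1cc3c(cc1OCOC)OC(C)(C)C=C3)CC2=O | intermediate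
20 | (2S)-7-hydroxy-2-(7-hydroxy-2,2-dimethyl-2H-chromen-6-yl)-8-(3-methylbut-2-en-1-yl)-2,3-dihydro-4H-chromen-4-one | CC(C)=CCc1c(O)ccc2c1O[C@H](c1cc3c(cc1O)OC(C)(C)C=C3)CC2=O | target

**Step count and risks**

Total step count: 10. Longest linear sequence: 7 steps (steps 1, 2, 3, 4, 8, 9, 10).

Steps most likely to fail:

Step 9. What may go wrong: poor facial selectivity of hydride delivery to the hindered pyranone that carries an ortho-substituted aryl group at C2, or ring opening of the metal enolate by loss of the C8a phenoxide before it is silylated, which would erode the enantiomeric purity. Fallback: setting out from flavone 17, non-selective 1,4-reduction with LiBH(s-Bu)3 in THF at −78 °C with an acetic acid quench should give the racemic flavanone F1. Kinetic resolution by asymmetric transfer hydrogenation (RuCl[(R,R)-TsDPEN](p-cymene) or its antipode, HCO2H/Et3N, EtOAc, rt), with the catalyst antipode chosen so that the 2R ketone is reduced to the cis-(2R,4R)-flavan-4-ol F2, should leave the 2S ketone untouched. This ketone is compound 19, at which the route is rejoined after chromatography, with at most half of the material.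

Step 8. What may go wrong: O-acylation or double acylation of the enolate in place of C-acylation, and stalling of the ring closure at the chelated lithium diketonate in front of the hindered, electron-rich fluoroarene. Fallback: setting out from aryl bromide 5, bromine–lithium exchange (n-BuLi, THF, −78 °C) and formylation with DMF should give the aldehyde F3. Aldol addition of lithium enolate 15 (from ketone 14 and LiN(SiMe3)2, −78 °C) should give the β-hydroxy ketone F4, and buffered Dess–Martin oxidation (NaHCO3, CH2Cl2) the free 1,3-diketone F5. Separate ring closure with K2CO3 in DMF at 90 °C, under a potassium counter-ion, returns to flavone 17.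

Step 2. What may go wrong: loss of LiF from the ortho-fluoro aryllithium before transmetalation, or attack of the organocopper at the γ-carbon of prenyl bromide (SN2′), which would put a reverse-prenyl group on the ring. Fallback: setting out from compound 2, the same lithiation followed by an iodine quench at −78 °C should give the aryl iodide F6. Stille coupling with tributyl(3-methylbut-2-en-1-yl)stannane (Pd(PPh3)4, DMF, 80 °C), selective for the C–I bond over the C–Br bond, returns to compound 5.

**Further compounds**

F1 | step 9 | rac-7-(methoxymethoxy)-2-[7-(methoxymethoxy)-2,2-dimethyl-2H-chromen-6-yl]-8-(3-methylbut-2-en-1-yl)-2,3-dihydro-4H-chromen-4-one | CC(C)=CCc1c(OCOC)ccc2c1OC(c1cc3c(cc1OCOC)OC(C)(C)C=C3)CC2=O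
F2 | step 9 | (2R,4R)-7-(methoxymethoxy)-2-[7-(methoxymethoxy)-2,2-dimethyl-2H-chromen-6-yl]-8-(3-methylbut-2-en-1-yl)-3,4-dihydro-2H-chromen-4-ol | CC(C)=CCc1c(OCOC)ccc2c1O[C@@H](c1cc3c(cc1OCOC)OC(C)(C)C=C3)C[C@H]2O
F3 | step 8 | 2-fluoro-4-(methoxymethoxy)-3-(3-methylbut-2-en-1-yl)benzaldehyde | COCOc1ccc(C=O)c(F)c1CC=C(C)C
F4 | step 8 | rac-3-[2-fluoro-4-(methoxymethoxy)-3-(3-methylbut-2-en-1-yl)phenyl]-3-hydroxy-1-[7-(methoxymethoxy)-2,2-dimethyl-2H-chromen-6-yl]propan-1-one | COCOc1ccc(C(O)CC(=O)c2cc3C=CC(C)(C)Oc3cc2OCOC)c(F)c1CC=C(C)C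
F5 | step 8 | 1-[2-fluoro-4-(methoxymethoxy)-3-(3-methylbut-2-en-1-yl)phenyl]-3-[7-(methoxymethoxy)-2,2-dimethyl-2H-chromen-6-yl]propane-1,3-dione | COCOc1ccc(C(=O)CC(=O)c2cc3C=CC(C)(C)Oc3cc2OCOC)c(F)c1CC=C(C)C
F6 | step 2 | 1-bromo-2-fluoro-3-iodo-4-(methoxymethoxy)benzene | COCOc1ccc(Br)c(F)c1I
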